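The plan rests on cutting ring A at C1–C10 and C4–C5 (labdane numbering). Ring B, whose methyls C17 and C20 flank C9, is the substitution pattern of 2,6-dimethylbenzoquinone, and C1–C2(O)–C3–C4(CH3)2 is that of mesityl oxide. In one flask a catalyst-controlled [4+2] addition of the cross-conjugated silyl dienol ether of mesityl oxide to the quinone closes ring A, sets C10, and, after base epimerisation of C5, delivers the trans-decalin with C7=C8 and C17 in place. The precursor pair is thus a 2-silyloxy-4-methylpenta-1,3-diene and the quinone as bought. C6 is then deoxygenated, the side chain is joined at C9 through C11, and C2 is reduced to the equatorial alcohol.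

Key step: step 2

Remarks and assumptions
- Numbering: all bicyclic compounds carry labdane numbers. C1–C10 are the decalin carbons (ring A = C1–C5, C10; ring B = C5–C10), C18/C19 are the methyls on C4, C17 is the methyl on C8, C20 the methyl on C10, and C11–C15 is the chain on C9 with methyl C16 on C13. The target is (2R,5R,9R,10R,13S).
- Assumption: the sense of induction in step 2 is taken from the accepted binding model of this catalyst family (boron on the C6 carbonyl lone pair syn to C5, C5–H···O contact, diene on the face away from the neighbouring phenyl group). It is to be confirmed on the first batch; the mirror-image catalyst is equally accessible.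
- Assumption: (R)-2-methylsuccinic acid 4-methyl ester (11) is bought; it already differentiates the two carboxyl groups.
- Design choices: a triisopropylsilyl enol ether is used because it must survive a strongly acidic catalyst and eight further steps. C6 is removed by reductive cleavage next to the C9 ketone, since a π-allylpalladium/formate reduction would be expected to deliver hydride to the more substituted terminus C8.

Step 1
Reactants: 1 mesityl oxide
Product: 2 4-methyl-2-(triisopropylsilyloxy)penta-1,3-diene
Conditions: LiN(iPr)2, THF, −78 °C; then iPr3SiOTf, −78 → 0 °C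
Reagents that add atoms: triisopropylsilyl trifluoromethanesulfonate, CC(C)[Si](OS(=O)(=O)C(F)(F)F)(C(C)C)C(C)C
Why: Kinetic deprotonation of the enone at the α′-methyl gives the cross-conjugated lithium dienolate, which the silyl triflate traps on oxygen (silyl enol ether formation).

Step 2
Reactants: 2 4-methyl-2-(triisopropylsilyloxy)penta-1,3-diene; 3 2,6-dimethyl-1,4-benzoquinone
Product: 5 trans-fused enedione silyl enol ether (5R,10R; 6,9-dioxo; C7=C8; C2=C3), via cis-fused cycloadduct 4 (not isolated)
Conditions: (S)-1-(2-methylphenyl)-3,3-diphenyltetrahydro-1H,3H-pyrrolo[1,2-c][1,3,2]oxazaborole·HNTf2 (20 mol %), 2 (1.5 equiv), CH2Cl2, −78 → −40 °C; then DBU (1 equiv), −40 °C → rt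
Reagents that add atoms: none
Why: The boron cation should bind the C6 carbonyl (flanked by two CH groups, the less hindered one) on the lone pair syn to C5, which makes the methyl-bearing C10 the most electrophilic carbon, so the nucleophilic CH2 terminus C1 of the silyloxydiene bonds to C10 and the dimethyl-substituted terminus C4 to C5, either in a concerted but highly asynchronous [4+2] addition or as a Mukaiyama–Michael addition followed by collapse of the silyloxyallyl cation onto the boron enolate. The closest known reaction type is the oxazaborolidinium-catalysed enantioselective Diels–Alder reaction of methyl-substituted benzoquinones with 2-silyloxybutadienes, and additions of 4,4-disubstituted 2-silyloxydienes to hindered cyclic enones under strong Lewis acids are known in racemic form; their combination is untested and is where the route carries its risk. Ring A is closed as a carbocycle by cycloaddition, or in the stepwise limit by 6-endo-trig attack of C5 on C4. C10 is set by the catalyst, which leaves one face of the C5=C10 bond open while the other lies over a phenyl group; C5 is first cis to the C10 methyl (suprafacial addition) and is then brought to the trans fusion under thermodynamic control by DBU through the C5–C6 enolate. The step needs the orientation C1-to-C10, secured by the match of the nucleophilic diene terminus with the β-carbon of the coordinated carbonyl and reinforced sterically because the crowded terminus C4 meets the CH carbon C5; the adduct cannot aromatise because C10 is quaternary. The second quinone double bond is untouched and already is C7=C8 with C17.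

Step 3
Reactants: 5 trans-fused enedione silyl enol ether
Product: 6 C6 allylic alcohol (5R,6S,10R; 9-oxo; C7=C8)
Conditions: NaBH4, CeCl3·7H2O, MeOH/CH2Cl2, −78 °C
Reagents that add atoms: none
Why: Luche reduction (1,2-selective) should take the C6 carbonyl because C9 is flanked by quaternary C10 and methyl-bearing C8, with hydride expected from the face opposite the C10 methyl; the C6 centre is temporary and its configuration is of no consequence.

Step 4
Reactants: 6 C6 allylic alcohol
Product: 7 C6 acetate (5R,6S,10R)
Conditions: Ac2O, DMAP, Et3N, CH2Cl2, rt → 40 °C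
Reagents that add atoms: acetic anhydride, CC(=O)OC(C)=O
Why: DMAP-catalysed acylation turns the hydroxyl into a leaving group for the next step, with gentle warming allowed for because the hydroxyl lies syn to the C10 and axial C4 methyls.

Step 5
Reactants: 7 C6 acetate
Product: 9 conjugated enone (5R,10R; 9-oxo; C7=C8; C6 is CH2), via deconjugated ketone 8 (not isolated)
Conditions: SmI2 (2.5 equiv), THF/MeOH, −78 °C; aqueous work-up; DBU, CH2Cl2, rt on the crude
Reagents that add atoms: none
Why: Divalent samarium reduces the C9 enone and the resulting allyl anion expels the γ-acetate (reductive cleavage of a vinylogous α-acyloxy ketone) to a dienolate that is protonated mainly at C8, after which DBU returns the double bond to conjugation at C7=C8; C5 is not acidic at this stage and keeps its configuration.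

Step 6
Reactants: 9 conjugated enone
Product: 10 cross-conjugated diene (5R,10R; exocyclic C9=C11; C7=C8)
Conditions: Cp2TiMe2 (3 equiv), toluene/THF, 70 °C, dark
Reagents that add atoms: dimethyltitanocene Cp2TiMe2, C[Ti+2]C.c1cc[cH-]c1.c1cc[cH-]c1
Why: Petasis methylenation, in which thermolysis gives the small, non-basic titanium methylidene Cp2Ti=CH2, is suited to a hindered ketone that would resist a Wittig ylide, and it tolerates silyl enol ethers.

Step 7
Reactants: 11 (R)-2-methylsuccinic acid 4-methyl ester
Product: 13 (R)-4-methyldihydrofuran-2(3H)-one, via hydroxy ester 12 (not isolated)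
Conditions: BH3·SMe2, THF, 0 °C → rt; MeOH; then TsOH (cat.), CH2Cl2, rt
Reagents that add atoms: none
Why: Borane reduces the free carboxylic acid much faster than the ester (chemoselective borane reduction) and the γ-hydroxy ester lactonises under acid catalysis, the stereocentre not being involved.

Step 8
Reactants: 13 (R)-4-methyldihydrofuran-2(3H)-one
Product: 15 ethyl (R)-4-bromo-3-methylbutanoate, via bromo acid 14 (not isolated)
Conditions: HBr (gas), EtOH, 0 °C → rt
Reagents that add atoms: hydrogen bromide, Br; ethanol, CCO
Why: Bromide opens the protonated γ-lactone at the O–CH2 carbon (SN2) and the acid is esterified in the same medium (Fischer esterification), the stereocentre being β to both reacting carbons.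

Step 9
Reactants: 10 cross-conjugated diene; 15 ethyl (R)-4-bromo-3-methylbutanoate
Product: 17 coupled ethyl ester (ring centres as in the target; 13S; C2=C3 silyl enol ether), via C11 alkylborane 16 (not isolated)
Conditions: 9-BBN, THF, 0 → 40 °C; then 15, Pd(OAc)2 (5 mol %), PCy3 (10 mol %), K3PO4·H2O, THF, rt → 40 °C
Reagents that add atoms: none
Why: 9-BBN should add only to the 1,1-disubstituted C9=C11 bond (boron to C11) from the face opposite the axial C10 methyl, which places H on C9 anti to C20 and so sets C9, and the primary alkylborane then joins C11 to C12 of the primary bromide under zerovalent palladium/PCy3 (alkyl–alkyl Suzuki–Miyaura coupling), conditions that tolerate esters.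

Step 10
Reactants: 17 coupled ethyl ester
Product: 18 keto ester, ethyl 2-oxolabd-7-en-15-oate (5R,9R,10R,13S)
Conditions: Bu4NF, AcOH, THF, 0 °C → rt
Reagents that add atoms: none
Why: Fluoride cleaves the Si–O bond and acetic acid protonates the enolate at C3 (desilylation of a silyl enol ether), releasing the C2 ketone without touching the ester or C7=C8.

Step 11
Reactants: 18 keto ester
Product: 19 labd-7-ene-2,15-diol (2R,5R,9R,10R,13S)
Conditions: Li, NH3(l), THF, EtOH, −78 → −33 °C
Reagents that add atoms: none
Why: Dissolving-metal reduction should give the thermodynamically preferred equatorial C2 alcohol (the axial epimer, which a borohydride attacking from the open side would give, is syn-diaxial to the C10 methyl and the axial C4 methyl), and the ethyl ester is reduced to the C15 alcohol in the same flask (Bouveault–Blanc reduction) while the isolated trisubstituted alkene is inert.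

Step 12
Reactants: 19 labd-7-ene-2,15-diol
Product: 20 labd-7-ene-2,15-diyl diacetate (2R,5R,9R,10R,13S), CNP0220683.1
Conditions: Ac2O, pyridine, DMAP (cat.), CH2Cl2, rt
Reagents that add atoms: acetic anhydride, CC(=O)OC(C)=O
Why: DMAP-catalysed acetylation of an unhindered primary alcohol and an equatorial secondary alcohol should give the diacetate.

Compound list
1 | mesityl oxide (4-methylpent-3-en-2-one) | CC(C)=CC(C)=O | starting material
2 | 4-methyl-2-(triisopropylsilyloxy)penta-1,3-diene | C=C(O[Si](C(C)C)(C(C)C)C(C)C)C=C(C)C | intermediate
3 | 2,6-dimethyl-1,4-benzoquinone | CC1=CC(=O)C=C(C)C1=O | starting material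
4 | cis-fused cycloadduct: 6,9-dioxo, C7=C8 with C17, C2=C3 enol ether with 2-OSi(iPr)3, C5-H and C10-CH3 on the same face (5S,10R); formed in the flask | O=C1C(C)=CC(=O)[C@H]2C(C)(C)C=C(O[Si](C(C)C)(C(C)C)C(C)C)C[C@@]12C | intermediate
5 | trans-fused enedione, (4aR,8aR)-2,5,5,8a-tetramethyl-7-(triisopropylsilyloxy)-4a,5,8,8a-tetrahydronaphthalene-1,4-dione; C5-H and C10-CH3 on opposite faces (5R,10R) | O=C1C(C)=CC(=O)[C@@H]2C(C)(C)C=C(O[Si](C(C)C)(C(C)C)C(C)C)C[C@@]12C | intermediate
6 | C6 alcohol: as 5 with C6 as CH–OH, hydroxyl on the face of the C10 methyl (5R,6S,10R), expected major epimer | O=C1C(C)=C[C@H](O)[C@@H]2C(C)(C)C=C(O[Si](C(C)C)(C(C)C)C(C)C)C[C@@]12C | intermediate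
7 | C6 acetate of 6 (5R,6S,10R) | O=C1C(C)=C[C@H](OC(C)=O)[C@@H]2C(C)(C)C=C(O[Si](C(C)C)(C(C)C)C(C)C)C[C@@]12C | intermediate
8 | deconjugated ketone: 9-oxo, C6=C7, C8 sp3 (epimer mixture), 2-silyl enol ether; formed in the flask | O=C1C(C)C=C[C@@H]2C(C)(C)C=C(O[Si](C(C)C)(C(C)C)C(C)C)C[C@@]12C | intermediate
9 | conjugated enone, (4aR,8aR)-2,5,5,8a-tetramethyl-7-(triisopropylsilyloxy)-4a,5,8,8a-tetrahydronaphthalen-1(4H)-one (5R,10R) | O=C1C(C)=CC[C@@H]2C(C)(C)C=C(O[Si](C(C)C)(C(C)C)C(C)C)C[C@@]12C | intermediate
10 | diene: as 9 with C9=O replaced by exocyclic C9=C11H2 (5R,10R) | C=C1C(C)=CC[C@@H]2C(C)(C)C=C(O[Si](C(C)C)(C(C)C)C(C)C)C[C@@]12C | intermediate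
11 | (R)-2-methylsuccinic acid 4-methyl ester, (R)-4-methoxy-2-methyl-4-oxobutanoic acid | COC(=O)C[C@@H](C)C(=O)O | starting material
12 | methyl (R)-4-hydroxy-3-methylbutanoate; formed in the flask | COC(=O)C[C@@H](C)CO | intermediate
13 | (R)-4-methyldihydrofuran-2(3H)-one | O=C1C[C@@H](C)CO1 | intermediate
14 | (R)-4-bromo-3-methylbutanoic acid; formed in the flask | OC(=O)C[C@@H](C)CBr | intermediate
15 | ethyl (R)-4-bromo-3-methylbutanoate | CCOC(=O)C[C@@H](C)CBr | intermediate
16 | C11 alkylborane: C11H2 of the bicycle bonded to the boron of 9-borabicyclo[3.3.1]nonane, C9-H anti to the C10 methyl, C7=C8, 2-silyl enol ether; formed in the flask | C(B1C2CCCC1CCC2)[C@@H]1C(C)=CC[C@@H]2C(C)(C)C=C(O[Si](C(C)C)(C(C)C)C(C)C)C[C@@]12C | intermediate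
17 | ethyl 2-(triisopropylsilyloxy)labda-2,7-dien-15-oate, C5, C9, C10 arranged as in the target, 13S | CCOC(=O)C[C@@H](C)CC[C@@H]1C(C)=CC[C@@H]2C(C)(C)C=C(O[Si](C(C)C)(C(C)C)C(C)C)C[C@@]12C | intermediate
18 | ethyl 2-oxolabd-7-en-15-oate (5R,9R,10R,13S) | CCOC(=O)C[C@@H](C)CC[C@@H]1C(C)=CC[C@@H]2C(C)(C)CC(=O)C[C@@]12C | intermediate
19 | labd-7-ene-2,15-diol (2R,5R,9R,10R,13S), C2 hydroxyl equatorial and anti to the C10 methyl | OCC[C@@H](C)CC[C@@H]1C(C)=CC[C@@H]2C(C)(C)C[C@@H](O)C[C@@]12C | intermediate
20 | labd-7-ene-2,15-diyl diacetate (2R,5R,9R,10R,13S), CNP0220683.1 | CC(=O)OCC[C@@H](C)CC[C@@H]1C(C)=CC[C@@H]2C(C)(C)C[C@@H](OC(C)=O)C[C@@]12C | target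

Total step count: 12. Longest linear sequence: 10 steps (steps 1–6 and 9–12, from mesityl oxide); steps 7–8 make the side-chain bromide.

Steps most likely to fail

1. Step 2. The ring closure may be slow or stall at the dimethyl-substituted diene terminus, the diene may be lost to protodesilylation under the acidic catalyst, facial control may be insufficient, or equilibration to the trans fusion may be incomplete. The fallback sets out from 2 and 3 and comes back at 5. The cycloaddition is run without asymmetric induction under the mixed Lewis acid AlBr3/AlMe3 (toluene/CH2Cl2, low temperature), a combination known to force [4+2] additions of 4,4-disubstituted 2-silyloxydienes to hindered cyclic enones. DBU treatment as before then gives the racemate: 5 together with the enantiomeric trans enedione F2, formed through 4 and the enantiomeric cis adduct F1. The racemate is separated by preparative chromatography on a chiral stationary phase (cellulose tris(3,5-dimethylphenylcarbamate)), and 5 re-enters at step 3.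

2. Step 9. Oxidative addition to the β-branched bromide and transmetalation of the hindered alkylborane may both be slow, so that β-hydride elimination and protodeboronation take over; the hydroboration may also show incomplete facial selectivity. The fallback sets out from 10 (through borane 16) and comes back at 17. Borane 16 is oxidised (NaBO3·4H2O, THF/H2O) to the C11 alcohol F3, and CBr4/PPh3/imidazole converts it into the C11 bromide F4. Magnesium in THF gives the C11 Grignard reagent F5, which is coupled with bromide 15 under Li2CuCl4 catalysis in THF/NMP at 0 °C (copper-catalysed Grignard–alkyl halide coupling, which tolerates esters) to give 17.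

3. Step 6. Methylene transfer to the doubly flanked C9 ketone may be sluggish, so that thermal decay of the titanium reagent outpaces olefination. The fallback sets out from 9 and comes back at 10, as a Peterson olefination in two stages. Me3SiCH2Li with anhydrous CeCl3 (THF, −78 °C) adds to C9 to give the β-hydroxysilane F6 (either C9 epimer serves), and KH (THF, 0 °C → rt) eliminates it to 10.

Further compounds
F1 | step 2 | enantiomeric cis adduct (mirror image of 4, formed in the flask) | O=C1C(C)=CC(=O)[C@@H]2C(C)(C)C=C(O[Si](C(C)C)(C(C)C)C(C)C)C[C@]12C
F2 | step 2 | enantiomeric trans enedione (mirror image of 5) | O=C1C(C)=CC(=O)[C@H]2C(C)(C)C=C(O[Si](C(C)C)(C(C)C)C(C)C)C[C@]12C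
F3 | step 9 | C11 alcohol (C9-H anti to the C10 methyl, C7=C8, 2-silyl enol ether) | OC[C@@H]1C(C)=CC[C@@H]2C(C)(C)C=C(O[Si](C(C)C)(C(C)C)C(C)C)C[C@@]12C
F4 | step 9 | C11 bromide | BrC[C@@H]1C(C)=CC[C@@H]2C(C)(C)C=C(O[Si](C(C)C)(C(C)C)C(C)C)C[C@@]12C
F5 | step 9 | C11 Grignard reagent | Br[Mg]C[C@@H]1C(C)=CC[C@@H]2C(C)(C)C=C(O[Si](C(C)C)(C(C)C)C(C)C)C[C@@]12C
F6 | step 6 | β-hydroxysilane (C9 carrying OH and CH2SiMe3, the latter drawn on the face opposite the C10 methyl) | C[Si](C)(C)C[C@@]1(O)C(C)=CC[C@@H]2C(C)(C)C=C(O[Si](C(C)C)(C(C)C)C(C)C)C[C@@]12C
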